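Ring B (O, C9, C10, C11, C12) carries a bromine on each exocyclic carbon next to its oxygen, C8 and C13; this Br–C8–C9–O–C12–C13–Br array is the footprint of Br2 adding across an epoxy alkene. Everything therefore rests on disconnecting O–C12: an acyclic cis-8,9-epoxide that holds the whole C15 chain, a free C10 hydroxyl and an (E)-C12=C13 alkene is treated with bromine, which closes ring B by 5-exo attack of the epoxide oxygen on the bromonium ion and opens the epoxonium ion at propargylic C8 with bromide, setting C8, C12, C13 and both C–Br bonds at once. Gold-catalysed 5-exo-dig closure of O10–H onto C7 then forms ring A and the (Z)-enol ether.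

Key step: step 7

Remark: carbons are numbered C1 (terminal alkyne carbon) to C15 (methyl) along the chain, ring A is O/C7/C8/C9/C10 and ring B is O/C9/C10/C11/C12; the names of the C15 compounds 11 to 16 and all atom labels in the text keep this numbering.

Step 1
Reactants: 1 methyl (E)-hex-3-enoate; 2 1,4-bis(trimethylsilyl)buta-1,3-diyne
Product: 4 (E)-1-(trimethylsilyl)deca-7-ene-1,3-diyn-5-one, via lithium diynide 3 (not isolated)
Conditions: 2, MeLi·LiBr, THF, −78 °C → rt; then −78 °C, BF3·OEt2, then 1; AcOH/aq. NH4Cl quench at −78 °C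
Reagents that add atoms: none
Why: Alkynyl ketone synthesis by acylation of a lithium acetylide with an ester under BF3 activation: MeLi cleaves one C–Si bond of 2 to give 3, and the BF3-bound tetrahedral adduct formed with 1 should survive until work-up, which prevents double addition and, at −78 °C, deprotonation of the doubly activated methylene next to the carbonyl.

Step 2
Reactants: 4 (E)-1-(trimethylsilyl)deca-7-ene-1,3-diyn-5-one
Product: 5 (5S,7E)-1-(trimethylsilyl)deca-7-ene-1,3-diyn-5-ol
Conditions: Ru[(S,S)-TsNCH(Ph)CH(Ph)NH](p-cymene) (2 mol %), i-PrOH, 25 °C, no added base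
Reagents that add atoms: none
Why: Noyori-type asymmetric transfer hydrogenation of an alkynyl ketone, in which the diynyl group takes the role of the aryl group in the six-membered hydride-transfer transition state, so that the (S,S)-catalyst should give the (S)-carbinol (the future C10) and leave the alkynes and the β,γ-alkene untouched.

Step 3
Reactants: 5 (5S,7E)-1-(trimethylsilyl)deca-7-ene-1,3-diyn-5-ol
Product: 7 (3Z,5S,7E)-deca-3,7-dien-1-yn-5-ol, via silyl enynol 6 (not isolated)
Conditions: Zn dust activated with Cu(OAc)2 and AgNO3, MeOH/H2O 1:1, 40 °C; filter; then K2CO3, rt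
Reagents that add atoms: none
Why: Activated-zinc cis-semireduction of a conjugated diynol should act on the triple bond next to the hydroxyl, the silyl-capped one being shielded, to set the (Z)-alkene (the future C8=C9), after which carbonate-catalysed methanolysis of the alkynyl–silicon bond frees the terminal alkyne in the same methanolic medium.

Step 4
Reactants: 7 (3Z,5S,7E)-deca-3,7-dien-1-yn-5-ol; 8 (Z)-1,3-dichloroprop-1-ene
Product: 9 (3E,6S,7Z,12Z)-13-chlorotrideca-3,7,12-trien-9-yn-6-ol
Conditions: CuI (10 mol %), K2CO3, n-Bu4NCl, DMF, rt, excess 8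
Reagents that add atoms: none
Why: Copper-catalysed alkyne–allyl coupling: the copper acetylide of 7 displaces the allylic chloride of 8 in an SN2 sense under phase-transfer conditions, which creates the skipped C5 methylene and keeps the (Z)-vinyl chloride for the next step.

Step 5
Reactants: 9 (3E,6S,7Z,12Z)-13-chlorotrideca-3,7,12-trien-9-yn-6-ol; 10 ethynyl(trimethyl)silane
Product: 11 (3Z,8Z,10S,12E)-1-(trimethylsilyl)pentadeca-3,8,12-triene-1,6-diyn-10-ol
Conditions: PdCl2(PhCN)2 (5 mol %), CuI (10 mol %), piperidine, rt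
Reagents that add atoms: none
Why: Sonogashira coupling of a (Z)-vinyl chloride, which proceeds with retention of alkene geometry and installs C1–C2 as the silyl-protected alkyne of the (Z)-enyne.

Step 6
Reactants: 11 (3Z,8Z,10S,12E)-1-(trimethylsilyl)pentadeca-3,8,12-triene-1,6-diyn-10-ol
Product: 12 (3Z,8S,9R,10S,12E)-8,9-epoxy-1-(trimethylsilyl)pentadeca-3,12-diene-1,6-diyn-10-ol (cis-epoxide, threo to the C10 hydroxyl)
Conditions: Ti(OiPr)4 (20 mol %), t-BuOOH (anhydrous, in decane), 4 Å MS, CH2Cl2, −20 °C
Reagents that add atoms: tert-butyl hydroperoxide, CC(C)(C)OO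
Why: Hydroxyl-directed titanium-alkoxide/hydroperoxide epoxidation, which should touch only the allylic C8=C9 alkene and, because allylic 1,3-strain in the (Z)-allylic alcohol holds the C10–H in the alkene plane, deliver oxygen on the face that gives the threo cis-epoxy alcohol (8S,9R).

Step 7
Reactants: 12 (3Z,8S,9R,10S,12E)-8,9-epoxy-1-(trimethylsilyl)pentadeca-3,12-diene-1,6-diyn-10-ol
Product: 14 (2R,3S,5R)-2-[(1R,5Z)-1-bromo-8-(trimethylsilyl)oct-5-ene-2,7-diyn-1-yl]-5-[(1S)-1-bromopropyl]oxolan-3-ol, via bromo epoxonium bromide 13 (not isolated)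
Conditions: Br2 (1.0 equiv, slow addition of a dilute solution), CH2Cl2 (0.02 M), −78 °C, dark; aq. Na2S2O3/NaHCO3 quench
Reagents that add atoms: bromine, BrBr
Why: Br2 forms a reversible bromonium ion at the only isolated alkene (C12=C13; the enyne and alkyne π systems are less nucleophilic), and the oxirane oxygen captures it at C12 in a 5-exo closure that forges the O–C12 bond of ring B and gives the 1-oxoniabicyclo[3.1.0]hexane 13. The bromide counter-ion then opens 13 at the exocyclic, propargylic carbon C8 with inversion, so one reagent supplies both C–Br bonds. The closest known reaction type is the bromine-induced cyclisation of γ,δ-epoxy alkenes to bromoalkyl tetrahydrofurans with halide termination. C12 and C13 are set together by anti addition across the (E)-alkene, C8 by SN2 inversion of the cis-epoxide carbon, and C9 and C10 are carried over unchanged. The step needs three selectivities: the alkene π-face (the alkynyl arm of the cis-epoxide and the C10 oxygen lie on the concave face of the forming bicycle, so C13 should be taken up on the convex face, giving the 2,5-trans ring), 5-exo attack by the epoxide over 5-endo attack by the free C10 hydroxyl, and opening at C8 over C9 (propargylic activation and retention of the five-membered ring).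

Step 8
Reactants: 14 (2R,3S,5R)-2-[(1R,5Z)-1-bromo-8-(trimethylsilyl)oct-5-ene-2,7-diyn-1-yl]-5-[(1S)-1-bromopropyl]oxolan-3-ol
Product: 15 (3Z,6Z,8S,9R,10S,12R,13S)-8,13-dibromo-7,10:9,12-diepoxy-1-(trimethylsilyl)pentadeca-3,6-dien-1-yne
Conditions: AuCl (5 mol %), K2CO3 (10 mol %), MeCN, rt
Reagents that add atoms: none
Why: Gold-catalysed 5-exo-dig hydroalkoxylation (cycloisomerisation of a 4-alkyn-1-ol): anti addition of the C10 hydroxyl and a proton across C6≡C7 should close ring A cis-fused to ring B and place C5 cis to the ring oxygen, i.e. the (Z)-enol ether, while the carbonate buffer and the silver-free catalyst spare the propargylic bromide and the acid-labile product.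

Step 9
Reactants: 15 (3Z,6Z,8S,9R,10S,12R,13S)-8,13-dibromo-7,10:9,12-diepoxy-1-(trimethylsilyl)pentadeca-3,6-dien-1-yne
Product: 16 (2Z,3S,3aR,5R,6aS)-3-bromo-5-[(1S)-1-bromopropyl]-2-[(3Z)-hex-3-en-5-yn-1-ylidene]hexahydrofuro[3,2-b]furan
Conditions: K2CO3, MeOH, 0 °C
Reagents that add atoms: none
Why: Base-catalysed protodesilylation (methanolysis of the alkynyl–silicon bond) should unmask the terminal alkyne without affecting the enol ether or the two secondary bromides at 0 °C.

Compound list
1 | methyl (E)-hex-3-enoate | CC/C=C/CC(=O)OC | starting material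
2 | 1,4-bis(trimethylsilyl)buta-1,3-diyne | C[Si](C)(C)C#CC#C[Si](C)(C)C | starting material
3 | lithium 4-(trimethylsilyl)buta-1,3-diyn-1-ide | [Li]C#CC#C[Si](C)(C)C | intermediate
4 | (E)-1-(trimethylsilyl)deca-7-ene-1,3-diyn-5-one | CC/C=C/CC(=O)C#CC#C[Si](C)(C)C | intermediate
5 | (5S,7E)-1-(trimethylsilyl)deca-7-ene-1,3-diyn-5-ol | O[C@@H](C/C=C/CC)C#CC#C[Si](C)(C)C | intermediate
6 | (3Z,5S,7E)-1-(trimethylsilyl)deca-3,7-dien-1-yn-5-ol | O[C@@H](C/C=C/CC)/C=C\C#C[Si](C)(C)C | intermediate
7 | (3Z,5S,7E)-deca-3,7-dien-1-yn-5-ol | O[C@@H](C/C=C/CC)/C=C\C#C | intermediate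
8 | (Z)-1,3-dichloroprop-1-ene | ClC/C=C\Cl | starting material
9 | (3E,6S,7Z,12Z)-13-chlorotrideca-3,7,12-trien-9-yn-6-ol | O[C@@H](C/C=C/CC)/C=C\C#CC/C=C\Cl | intermediate
10 | ethynyl(trimethyl)silane | C#C[Si](C)(C)C | starting material
11 | (3Z,8Z,10S,12E)-1-(trimethylsilyl)pentadeca-3,8,12-triene-1,6-diyn-10-ol | O[C@@H](C/C=C/CC)/C=C\C#CC/C=C\C#C[Si](C)(C)C | intermediate
12 | (3Z,8S,9R,10S,12E)-8,9-epoxy-1-(trimethylsilyl)pentadeca-3,12-diene-1,6-diyn-10-ol | O[C@@H](C/C=C/CC)[C@H]1O[C@H]1C#CC/C=C\C#C[Si](C)(C)C | intermediate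
13 | bicyclic bromo epoxonium bromide (1-oxoniabicyclo[3.1.0]hexane with O bonded to C8, C9 and C12, bromine on C13) | O[C@H]1C[C@H]([C@@H](Br)CC)[O+]2[C@H]1[C@@H]2C#CC/C=C\C#C[Si](C)(C)C.[Br-] | intermediate
14 | (2R,3S,5R)-2-[(1R,5Z)-1-bromo-8-(trimethylsilyl)oct-5-ene-2,7-diyn-1-yl]-5-[(1S)-1-bromopropyl]oxolan-3-ol (8R,9R,10S,12R,13S in chain numbering) | O[C@H]1C[C@H]([C@@H](Br)CC)O[C@H]1[C@H](Br)C#CC/C=C\C#C[Si](C)(C)C | intermediate
15 | (3Z,6Z,8S,9R,10S,12R,13S)-8,13-dibromo-7,10:9,12-diepoxy-1-(trimethylsilyl)pentadeca-3,6-dien-1-yne | C[Si](C)(C)C#C/C=C\C/C=C1\O[C@H]2C[C@H]([C@@H](Br)CC)O[C@H]2[C@@H]1Br | intermediate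
16 | (2Z,3S,3aR,5R,6aS)-3-bromo-5-[(1S)-1-bromopropyl]-2-[(3Z)-hex-3-en-5-yn-1-ylidene]hexahydrofuro[3,2-b]furan | C#C/C=C\C/C=C1\O[C@H]2C[C@H]([C@@H](Br)CC)O[C@H]2[C@@H]1Br | target

Total step count: 9. Longest linear sequence: 9 steps (1 → 16).

Steps most likely to fail

Step 7. The bromonium ion may be captured by the free C10 hydroxyl (5-endo) or by bromide before the epoxide oxygen reaches it, the oxirane may be opened by adventitious HBr, or the alkene faces may be poorly differentiated. The fallback separates the two events. It sets out from 12: MgBr2·OEt2 in Et2O at −20 °C should open the alkynyl epoxide at the propargylic carbon C8 with inversion to give (3Z,8R,9R,10S,12E)-8-bromo-1-(trimethylsilyl)pentadeca-3,12-diene-1,6-diyne-9,10-diol F1. N-Bromosuccinimide in MeCN at −20 °C should then close ring B by 5-exo bromoetherification through the C9 hydroxyl, now a true alcohol nucleophile, and the sequence comes back to the route at 14.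

Step 2. The doubly activated methylene of diynone 4 may enolise under the hydrogen-transfer catalyst, which would move the alkene into conjugation or erode the enantioselectivity. The fallback makes the carbinol by C–C bond formation instead of reduction. It sets out from 1 and 2: i-Bu2AlH in CH2Cl2 at −78 °C should reduce 1 to (E)-hex-3-enal F2, and MeLi·LiBr followed by aqueous quench should convert 2 into buta-1,3-diynyl(trimethyl)silane F3. Catalytic asymmetric alkynylation of F2 with F3 (Me2Zn, the ProPhenol enantiomer that delivers the (S)-carbinol, Ph3PO, toluene, 0 °C) comes back to the route at 5.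

Step 3. The zinc reduction may run on to the diene or attack the silylated triple bond, and the two alkynes may not be differentiated cleanly. The fallback assembles the (Z)-enyne by cross-coupling instead of semireduction. It sets out from 1: commercial lithium (trimethylsilyl)acetylide with BF3·OEt2 at −78 °C should give (E)-1-(trimethylsilyl)oct-5-en-1-yn-3-one F4. The transfer hydrogenation of step 2 should then give (3S,5E)-1-(trimethylsilyl)oct-5-en-1-yn-3-ol F5, and K2CO3 in MeOH should give (3S,5E)-oct-5-en-1-yn-3-ol F6. Hydroxyl-directed trans-hydroalumination with NaAlH2(OCH2CH2OMe)2 followed by iodine should give (1Z,3S,5E)-1-iodoocta-1,5-dien-3-ol F7. Sonogashira coupling of F7 with 10 (Pd(PPh3)4, CuI, Et2NH, rt) comes back to the route at 6, which is desilylated to 7 as in step 3.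

Further compounds
F1 | step 7 | (3Z,8R,9R,10S,12E)-8-bromo-1-(trimethylsilyl)pentadeca-3,12-diene-1,6-diyne-9,10-diol | O[C@@H](C/C=C/CC)[C@@H](O)[C@H](Br)C#CC/C=C\C#C[Si](C)(C)C
F2 | step 2 | (E)-hex-3-enal | CC/C=C/CC=O
F3 | step 2 | buta-1,3-diynyl(trimethyl)silane | C[Si](C)(C)C#CC#C
F4 | step 3 | (E)-1-(trimethylsilyl)oct-5-en-1-yn-3-one | CC/C=C/CC(=O)C#C[Si](C)(C)C
F5 | step 3 | (3S,5E)-1-(trimethylsilyl)oct-5-en-1-yn-3-ol | O[C@@H](C/C=C/CC)C#C[Si](C)(C)C
F6 | step 3 | (3S,5E)-oct-5-en-1-yn-3-ol | O[C@@H](C/C=C/CC)C#C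
F7 | step 3 | (1Z,3S,5E)-1-iodoocta-1,5-dien-3-ol | O[C@@H](C/C=C/CC)/C=C\I
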